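**Retrosynthetic overview**
1. The oxazole is disconnected last (Robinson–Gabriel) to the ketoamide 7; it is the only ring built, and it is formed in the final step.
2. The amide C–N bond of 7 leads to the α-aminoketone hydrochloride 4 and 5-bromo-1H-pyrrole-2-carboxylic acid 5, so the pyrrole bromine is bought in and no late-stage bromination is needed.
3. The C–N bond of 4 leads to the chloroketone 2 (Delépine), and the C3–acyl bond of 2 leads to 6-bromo-4-methoxy-1H-indole 1 (Friedel–Crafts).
4. The indole and pyrrole rings are purchased intact.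

Assumption: the target has no stereocentre or stereoaxis, so it is achiral and the "single enantiomer" requirement is moot; 1 and 5 are taken as catalogue compounds.

**Step 1**
Reactants: 1 6-bromo-4-methoxy-1H-indole
Product: 2 2-chloro-1-(6-bromo-4-methoxy-1H-indol-3-yl)ethan-1-one
Conditions: Et2AlCl (1.5 equiv), CH2Cl2, 0 °C, 30 min; then ClCH2COCl (1.2 equiv), 0 °C, 2 h; aq. NaHCO3
Reagents that add atoms: chloroacetyl chloride, O=C(Cl)CCl
Why: Friedel–Crafts C3-acylation of an N–H indole under Okauchi conditions; Et2AlCl activates the acid chloride and scavenges HCl, and C3 is the most nucleophilic position (reinforced by the 4-OMe group); no stereocentre is formed.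

**Step 2**
Reactants: 2 2-chloro-1-(6-bromo-4-methoxy-1H-indol-3-yl)ethan-1-one
Product: 4 2-amino-1-(6-bromo-4-methoxy-1H-indol-3-yl)ethan-1-one hydrochloride, via hexaminium chloride 3 (not isolated)
Conditions: hexamethylenetetramine (1.1 equiv), NaI (0.1 equiv), EtOH/MeCN, 50 °C; then conc. HCl, EtOH, 50 °C, 16 h; triturate with ice-cold water to remove NH4Cl
Reagents that add atoms: hexamethylenetetramine, C1N2CN3CN1CN(C2)C3; hydrogen chloride, Cl
Why: Delépine reaction; SN2 quaternisation of hexamine stops cleanly at mono-alkylation, and ethanolic HCl dismantles the cage to the primary amine, held as its hydrochloride so the α-aminoketone cannot self-condense to a dihydropyrazine.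

**Step 3**
Reactants: 4 2-amino-1-(6-bromo-4-methoxy-1H-indol-3-yl)ethan-1-one hydrochloride; 5 5-bromo-1H-pyrrole-2-carboxylic acid
Product: 7 N-[2-(6-bromo-4-methoxy-1H-indol-3-yl)-2-oxoethyl]-5-bromo-1H-pyrrole-2-carboxamide, via benzotriazolyl ester 6 (not isolated)
Conditions: 5 (1.1 equiv), EDC·HCl (1.3 equiv), HOBt (1.3 equiv), DMF, 0 °C, 30 min; then 4, NaHCO3 (3 equiv), 0 °C → rt, 12 h
Reagents that add atoms: none
Why: Carbodiimide/HOBt amide coupling; the pre-formed active ester traps the amine as the mild base slowly liberates it, which outruns aminoketone self-condensation, and the pyrrole and indole N–H groups are too weakly nucleophilic to be acylated.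

**Step 4**
Reactants: 7 N-[2-(6-bromo-4-methoxy-1H-indol-3-yl)-2-oxoethyl]-5-bromo-1H-pyrrole-2-carboxamide
Product: 8 2-(5-bromo-1H-pyrrol-2-yl)-5-(6-bromo-4-methoxy-1H-indol-3-yl)-1,3-oxazole
Conditions: POCl3 (neat), 80 °C, 1–2 h; then ice-water, EtOAc extraction
Reagents that add atoms: none
Why: Robinson–Gabriel cyclodehydration; POCl3 activates the vinylogous-amide ketone, the amide oxygen closes the five-membered ring, and loss of water aromatises to the 2,5-disubstituted oxazole with the indolyl group at C5 and the pyrrolyl group at C2; the product has no stereocentre.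

**Compound list**
1 | 6-bromo-4-methoxy-1H-indole | COc1cc(Br)cc2[nH]ccc12 | starting material
2 | 2-chloro-1-(6-bromo-4-methoxy-1H-indol-3-yl)ethan-1-one | COc1cc(Br)cc2[nH]cc(C(=O)CCl)c12 | intermediate
3 | 1-[2-(6-bromo-4-methoxy-1H-indol-3-yl)-2-oxoethyl]-1,3,5,7-tetraazaadamantan-1-ium chloride (hexaminium chloride) | COc1cc(Br)cc2[nH]cc(C(=O)C[N+]34CN5CN(CN(C5)C3)C4)c12.[Cl-] | intermediate
4 | 2-amino-1-(6-bromo-4-methoxy-1H-indol-3-yl)ethan-1-one hydrochloride | COc1cc(Br)cc2[nH]cc(C(=O)C[NH3+])c12.[Cl-] | intermediate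
5 | 5-bromo-1H-pyrrole-2-carboxylic acid | OC(=O)c1ccc(Br)[nH]1 | starting material
6 | 1H-benzotriazol-1-yl 5-bromo-1H-pyrrole-2-carboxylate (benzotriazolyl ester) | O=C(On1nnc2ccccc21)c1ccc(Br)[nH]1 | intermediate
7 | N-[2-(6-bromo-4-methoxy-1H-indol-3-yl)-2-oxoethyl]-5-bromo-1H-pyrrole-2-carboxamide | COc1cc(Br)cc2[nH]cc(C(=O)CNC(=O)c3ccc(Br)[nH]3)c12 | intermediate
8 | 2-(5-bromo-1H-pyrrol-2-yl)-5-(6-bromo-4-methoxy-1H-indol-3-yl)-1,3-oxazole | COc1cc(Br)cc2[nH]cc(-c3cnc(-c4ccc(Br)[nH]4)o3)c12 | target

**Totals and risks**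
Total step count: 4. Longest linear sequence: 4 steps (1 → 2 → 4 → 7 → 8).

The three steps most likely to fail are step 4, step 2 and step 1, in that order.

Step 4 (cyclodehydration) is the main risk. The indolyl ketone is a poorly electrophilic vinylogous amide, the pyrrole N–H could close onto the activated ketone to give a pyrrolo[1,2-a]pyrazinone, and the 2-bromopyrrole may not tolerate hot POCl3. The fallback sets out from 2 (with 5 as acyl donor) and comes back to the route at 8. It closes the oxazole by an aza-Wittig sequence, so the ketone is never activated. NaN3 in DMF at rt converts 2 into 2-azido-1-(6-bromo-4-methoxy-1H-indol-3-yl)ethan-1-one F1. Separately, oxalyl chloride with catalytic DMF in CH2Cl2 converts 5 into 5-bromo-1H-pyrrole-2-carbonyl chloride F2. PPh3 in toluene/THF at rt turns F1 (Staudinger reaction) into the iminophosphorane 1-(6-bromo-4-methoxy-1H-indol-3-yl)-2-[(triphenyl-λ5-phosphanylidene)amino]ethan-1-one F3. F3 reacts with F2 to give N-[2-(6-bromo-4-methoxy-1H-indol-3-yl)-2-oxoethyl]-5-bromo-1H-pyrrole-2-carboximidoyl chloride F4 (transient, C=N geometry immaterial). On warming to 60 °C with Et3N the ketone enol oxygen attacks the imidoyl carbon of F4 and gives 8 directly.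

Step 2 (Delépine amination) is the second risk. Cage cleavage may be incomplete, ammonium chloride co-precipitates with 4 and would later give the primary amide of 5, and any free aminoketone dimerises. The fallback sets out from 2 and comes back to the route at 4. It is a Gabriel-type amination: sodium diformylamide in MeCN at 70 °C gives N-[2-(6-bromo-4-methoxy-1H-indol-3-yl)-2-oxoethyl]-N-formylformamide F5. Refluxing ethanolic HCl then removes both formyl groups and 4 crystallises free of ammonium salts.

Step 1 (C3 chloroacetylation) is the third risk. N1-acylation, diacylation, or alkylation of the electron-rich indole by the chloroketone product could compete, and the peri 4-OMe group hinders C3. The fallback sets out from 1 and comes back to the route at 4, bypassing 2. Vilsmeier–Haack formylation (POCl3, DMF, 0 °C → rt; aq. NaOH) gives 6-bromo-4-methoxy-1H-indole-3-carbaldehyde F6. Van Leusen reaction with TosMIC (K2CO3, MeOH, reflux) gives 5-(6-bromo-4-methoxy-1H-indol-3-yl)-1,3-oxazole F7. Hydrolysis of this 2-unsubstituted oxazole with 6 M aq. HCl in 1,4-dioxane at 90 °C removes C2 as formic acid and leaves 4.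

**Further compounds**
F1 | step 4 | 2-azido-1-(6-bromo-4-methoxy-1H-indol-3-yl)ethan-1-one | COc1cc(Br)cc2[nH]cc(C(=O)CN=[N+]=[N-])c12
F2 | step 4 | 5-bromo-1H-pyrrole-2-carbonyl chloride | O=C(Cl)c1ccc(Br)[nH]1
F3 | step 4 | 1-(6-bromo-4-methoxy-1H-indol-3-yl)-2-[(triphenyl-λ5-phosphanylidene)amino]ethan-1-one | COc1cc(Br)cc2[nH]cc(C(=O)CN=P(c3ccccc3)(c3ccccc3)c3ccccc3)c12
F4 | step 4 | N-[2-(6-bromo-4-methoxy-1H-indol-3-yl)-2-oxoethyl]-5-bromo-1H-pyrrole-2-carboximidoyl chloride | COc1cc(Br)cc2[nH]cc(C(=O)CN=C(Cl)c3ccc(Br)[nH]3)c12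
F5 | step 2 | N-[2-(6-bromo-4-methoxy-1H-indol-3-yl)-2-oxoethyl]-N-formylformamide | COc1cc(Br)cc2[nH]cc(C(=O)CN(C=O)C=O)c12
F6 | step 1 | 6-bromo-4-methoxy-1H-indole-3-carbaldehyde | COc1cc(Br)cc2[nH]cc(C=O)c12
F7 | step 1 | 5-(6-bromo-4-methoxy-1H-indol-3-yl)-1,3-oxazole | COc1cc(Br)cc2[nH]cc(-c3cnco3)c12
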